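**Numbering used throughout**

Ring B is numbered O1, C2 (bears ring C), C3 (bears the hydroxymethyl carbon C6), C4 (bears the ketone carbon C7 and, through it, ring A), C5. TBS = tert-butyldimethylsilyl.

Compounds: 1 isovanillin; 2 dimethyl succinate; 3 Stobbe half-ester; 4 (R)-half-ester after hydrogenation; 5 hydroxy acid (in the flask); 6 phenolic lactone; 7 silylated lactone; 8 silylated isovanillin; 9 lithium enolate of 7 (in the flask); 10 aldol lactone; 11 triol; 12 open keto diol (precursor of the key step); 13 silylated ring B ketone, 3,4-cis (product of the key step); 14 3,4-cis bisphenol (in the flask); 15 target.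

## Analysis of the target

Target 15 is a 2,3,4-trisubstituted tetrahydrofuran (ring B) that carries the same aryl group, 3-hydroxy-4-methoxyphenyl, twice, directly on C2 (ring C) and through the C7 ketone on C4 (ring A), with the hydroxymethyl carbon C6 on C3. The three stereocentres are contiguous, (2S,3R,4S), and both neighbouring pairs are trans, so the target should be the thermodynamically preferred diastereomer. C4 is α to the ketone and can be equilibrated, and C2 is a benzylic ether carbon that follows its neighbour, so only C3 needs absolute control. The sensitive groups are the two guaiacol-type phenols (oxidation), the para-methoxybenzylic ether C2–O1 (acid, hydrogenolysis, further oxidation) and the β-alkoxy ketone C7–C4–C5–O1 (base). The difficulty is that two identical arenes sit at different oxidation levels, aryl ketone and benzylic ether, and that the phenol protecting groups must leave at the end without reduction or strong acid. The plan rests on the O1–C2 bond, which joins the benzylic carbon C2, para to the methoxy group of ring C, to the C5 oxygen. This is the bond that forms when a para-oxygen-stabilised benzylic cation is trapped by a side-chain hydroxyl, so ring B can be closed by oxidising the C2–H of an open-chain keto diol.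

## Retrosynthetic reasoning

**15 from 13.** The last operation removes the two silyl ethers and inverts C4. The open-chain route delivers ring B with the C3 and C4 substituents cis (13). Because C4 is α to C7, base equilibration through 14 should move the aroyl group to the less crowded face. Silyl protection is chosen because its removal needs neither hydrogen nor acid, both of which threaten the C2–O1 bond.

**13 from 12 (O1–C2).** The cut is placed at the benzylic ether and not at O1–C5 or at C2–aryl. Cutting here removes the ring and the C2 stereocentre together and leaves a diol in which C2 is a plain benzylic methylene. The forward reaction must remove hydride from C2, the only benzylic sp3 carbon of 12, and let the C5 hydroxyl capture the cation. The C6 hydroxyl cannot compete, since it would give a four-membered ring. Ring A is switched off by the ketone. C2 is set by C3.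

**12 from 11 and 10.** The ketone is taken back to a benzylic alcohol (11) and the two primary alcohols to a γ-lactone (10). The gain is that C5 and C6 arrive together from one carbonyl reduction, and that the ketone can be made by a benzylic-selective oxidation that ignores the primary alcohols.

**10 from 7 and 8 (C4–C7).** The lactone α-carbon is joined to the aldehyde carbon by an aldol addition. The forward reaction only has to place the new substituent trans to the arylmethyl group of 7. The carbinol configuration is irrelevant. The trans lactone maps onto the 3,4-cis arrangement of ring B, because C6 and C2 exchange their ring and side-chain roles at C3 when the lactone is opened and ring B is closed. This is why 12 and 13 carry C4 in the (R) configuration and the last step corrects it.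

**7 from 6, 4, 3, 1 and 2.** The lactone comes from half-ester 4 by reduction of the ester beside the carboxylate. C3, the only centre needing absolute control, is set by asymmetric hydrogenation of the alkene of 3. Compound 3 is the Stobbe condensation product of 1 and 2 (C2=C3 bond). The phenol stays free through these steps because a silyl ether would not survive the alkoxide, and it is silylated at the lactone stage (6 to 7).

**8 from 1.** The aldol partner is the silyl ether of the same aldehyde, so both arenes come from 1.

## Alternatives that were turned down

Alternative 1: Ring A is disconnected into a furan and an alkyne.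
- Key step: 3-methoxyfuran A1 and the terminal ynone A2 (ring B complete, ring C phenol and C6 alcohol as benzyl ethers) undergo a Diels–Alder reaction. Acid-induced opening of the oxygen bridge and aromatisation then give the ring A phenol A3.
- For: the orientation is right by polarity. The carbon of A1 next to methoxy is the nucleophilic end and bonds to the alkyne terminus of A2, so the acyl group ends para to methoxy and the former bridge oxygen becomes the meta hydroxyl. The ring A phenol of A3 is formed free and is distinct from the ring C phenol. On this point it is stronger than the chosen route, which cannot tell the two phenols apart, although 15 does not need that.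
- Against: ring A is the cheapest part of the target and is already present in 1. The key step forms no bond of ring B and sets none of the three stereocentres, so the whole stereochemical problem moves into the synthesis of A2. In A2, C4 lies between an ynone carbonyl and ring B, so it is very acidic and sits next to a strong Michael acceptor. Furan–alkyne cycloadditions are reversible. A3 still has to lose two benzyl ethers by hydrogenolysis beside a benzylic ether and an aryl ketone.
- Comparison: more steps for less structural gain. The chosen strategy takes both arenes from 1 and spends its key step on ring B and C2.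

Alternative 2: The C3–C4 bond of ring B and the C6–O bond are disconnected.
- Key step: the lithium enolate of ketone A4 is oxidised by ferrocenium hexafluorophosphate A5, [Fe(C5H5)2]PF6 (trivalent iron), to the C4 radical. This closes 5-exo-trig onto the vinyl group, and the C6 radical is trapped by TEMPO A6 to give the cyclised product A7.
- For: one operation makes a carbon–carbon bond, ring B and the C6–O bond. A4 is assembled convergently from two aryl pieces, and a chair-like transition state with the C2 aryl group pseudo-equatorial should give 2,3-trans. In bond-forming economy it is stronger than the chosen route.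
- Against: A4 is an open-chain β-alkoxy ketone, and its enolate can expel the allylic alkoxide before it is oxidised. A6 can capture the slowly cyclising α-keto radical at C4 before ring closure. C2 must be brought in as an enantiopure, ionisable aryl allyl ether. A7 needs reductive N–O cleavage and debenzylation by hydrogenolysis next to the benzylic ether.
- Comparison: three stereocentres depend on one radical cyclisation. The chosen route sets C3 by a widely precedented catalytic hydrogenation and lets C2 and C4 follow, with its one uncertain step run under mild conditions.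

Alternative 3: Both aryl–carbon bonds, C2–ring C and C7–ring A, are disconnected.
- Key step: triflic acid A10 ionises the ring B core A8 at both ends, the lactol acetate to an oxocarbenium ion at C2 and the acid chloride to an acylium ion at C7. Two molecules of 2-methoxyphenyl acetate A9 attack para to methoxy and give the triacetate A11.
- For: it uses the identity of rings A and C fully, bringing both in from one cheap arene in one step with the correct substitution pattern. In convergence it is stronger than the chosen route, which builds the two aryl-bearing carbons in separate steps (though from the same aldehyde 1).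
- Against: two different cations must form and react in one flask. A9 is a deactivated arene for acylation and an aryl ester prone to Fries rearrangement in superacid. Under the forcing conditions the new para-methoxybenzylic ether of ring B in A11 can re-ionise and arylate a second time with ring opening. The C6 acetate can participate at C2. A8, with two stereocentres in enantiopure form, needs a synthesis about as long as that of lactone 7.
- Comparison: the chosen route is longer in linear steps, but every bond is made by a reaction with close precedent and the one uncertain step is mild and late.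

Key step: step 9

## Route

Remark on the chemistry (assumption): the aldol of step 6 is taken to give the trans lactone, so 12 and 13 carry C4 in the (R) configuration (3,4-cis in ring B). This centre is α to the C7 ketone and is brought to the (S) configuration of 15 in step 10, so any partial epimerisation of C4 at the stage of 12 is of no consequence.

Step 1
Reactants: 1 isovanillin (3-hydroxy-4-methoxybenzaldehyde); 2 dimethyl succinate
Product: 3 (E)-4-(3-hydroxy-4-methoxyphenyl)-3-(methoxycarbonyl)but-3-enoic acid
Conditions: NaOMe (3 equiv), MeOH, reflux; then 2 M HCl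
Reagents that add atoms: none
Why: Stobbe condensation: the succinate enolate adds to the aldehyde, the aldolate lactonises onto the distal ester and base-induced ring opening gives the half-ester with the aryl group trans to the ester. The phenoxide of 1 is meta to the formyl group and does not conjugate with it, so one extra equivalent of base should suffice.

Step 2
Reactants: 3 (E)-4-(3-hydroxy-4-methoxyphenyl)-3-(methoxycarbonyl)but-3-enoic acid
Product: 4 (3R)-3-[(3-hydroxy-4-methoxyphenyl)methyl]-4-methoxy-4-oxobutanoic acid
Conditions: H2 (5 bar), [Rh(cod)((S,S)-Et-DuPhos)]BF4 (1 mol%), NaOMe (10 mol%), MeOH, rt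
Reagents that add atoms: none
Why: Asymmetric hydrogenation of a β-aryl itaconate half-ester with the cationic catalyst [Rh(cod)((S,S)-Et-DuPhos)]BF4: the carboxylate and the alkene chelate the metal and the ligand selects the alkene face, setting C3 of the target as the (R) acid. The (S,S) ligand is the hand expected for this sense in this substrate class; its antipode would be used should the sense prove opposite.

Step 3
Reactants: 4 (3R)-3-[(3-hydroxy-4-methoxyphenyl)methyl]-4-methoxy-4-oxobutanoic acid
Product: 6 (4R)-4-[(3-hydroxy-4-methoxyphenyl)methyl]oxolan-2-one, via hydroxy acid 5 (not isolated)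
Conditions: KOH (2 equiv), EtOH; CaCl2, NaBH4, EtOH, −10 °C to rt; then 3 M HCl, rt
Reagents that add atoms: none
Why: Chemoselective borohydride reduction: Ca(BH4)2 made in the flask reduces the ester but not the carboxylate, and acidification lactonises the γ-hydroxy acid 5. The stereocentre is not involved.

Step 4
Reactants: 6 (4R)-4-[(3-hydroxy-4-methoxyphenyl)methyl]oxolan-2-one
Product: 7 (4R)-4-{[3-(tert-butyldimethylsilyloxy)-4-methoxyphenyl]methyl}oxolan-2-one
Conditions: TBSCl, imidazole, DMF, rt
Reagents that add atoms: tert-butyldimethylsilyl chloride, CC(C)(C)[Si](C)(C)Cl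
Why: Imidazole-promoted silylation of a phenol; the lactone is inert to these conditions.

Step 5
Reactants: 1 isovanillin (3-hydroxy-4-methoxybenzaldehyde)
Product: 8 3-(tert-butyldimethylsilyloxy)-4-methoxybenzaldehyde
Conditions: TBSCl, imidazole, DMF, rt
Reagents that add atoms: tert-butyldimethylsilyl chloride, CC(C)(C)[Si](C)(C)Cl
Why: Imidazole-promoted silylation of a phenol, giving the non-enolisable aldol partner.

Step 6
Reactants: 7 (4R)-4-{[3-(tert-butyldimethylsilyloxy)-4-methoxyphenyl]methyl}oxolan-2-one; 8 3-(tert-butyldimethylsilyloxy)-4-methoxybenzaldehyde
Product: 10 (3S,4R)-3-{hydroxy[3-(tert-butyldimethylsilyloxy)-4-methoxyphenyl]methyl}-4-{[3-(tert-butyldimethylsilyloxy)-4-methoxyphenyl]methyl}oxolan-2-one (both carbinol epimers), via lithium enolate 9 (not isolated)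
Conditions: LiN(iPr)2 (LDA, 1.05 equiv), THF, −78 °C; then 8, −78 °C; aq. NH4Cl at −78 °C
Reagents that add atoms: none
Why: Lithium enolate aldol addition: the aldehyde approaches the enolate face opposite the neighbouring arylmethyl group, so the new ring stereocentre is trans to it. The carbinol carbon forms as a mixture, which does not matter because it becomes the ketone.

Step 7
Reactants: 10 trans aldol lactone, (3S,4R)-3-{hydroxy[3-(tert-butyldimethylsilyloxy)-4-methoxyphenyl]methyl}-4-{[3-(tert-butyldimethylsilyloxy)-4-methoxyphenyl]methyl}oxolan-2-one
Product: 11 (2R,3R)-2-{hydroxy[3-(tert-butyldimethylsilyloxy)-4-methoxyphenyl]methyl}-3-{[3-(tert-butyldimethylsilyloxy)-4-methoxyphenyl]methyl}butane-1,4-diol (both carbinol epimers)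
Conditions: LiAlH4 (2 equiv), THF, 0 °C; H2O, aq. NaOH work-up
Reagents that add atoms: none
Why: Hydride reduction of the lactone to the 1,4-diol, fast at 0 °C so that retro-aldol cleavage and attack on the aryl silyl ethers should not compete. No stereocentre is touched.

Step 8
Reactants: 11 triol, (2R,3R)-2-{hydroxy[3-(tert-butyldimethylsilyloxy)-4-methoxyphenyl]methyl}-3-{[3-(tert-butyldimethylsilyloxy)-4-methoxyphenyl]methyl}butane-1,4-diol
Product: 12 (2R,3R)-2-[3-(tert-butyldimethylsilyloxy)-4-methoxybenzoyl]-3-{[3-(tert-butyldimethylsilyloxy)-4-methoxyphenyl]methyl}butane-1,4-diol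
Conditions: activated MnO2 (15 equiv), CH2Cl2, rt
Reagents that add atoms: none
Why: Chemoselective benzylic alcohol oxidation: MnO2 oxidises the benzylic carbinol and leaves the two primary aliphatic alcohols. The neutral conditions spare the β-hydroxy ketone from dehydration, and both carbinol epimers converge on one ketone.

Step 9
Reactants: 12 open keto diol, (2R,3R)-2-[3-(tert-butyldimethylsilyloxy)-4-methoxybenzoyl]-3-{[3-(tert-butyldimethylsilyloxy)-4-methoxyphenyl]methyl}butane-1,4-diol
Product: 13 [(2S,3R,4R)-2-[3-(tert-butyldimethylsilyloxy)-4-methoxyphenyl]-3-(hydroxymethyl)oxolan-4-yl][3-(tert-butyldimethylsilyloxy)-4-methoxyphenyl]methanone (ring B numbering as above; 2,3-trans, 3,4-cis)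
Conditions: DDQ (1.1 equiv), 4 Å molecular sieves, CH2Cl2, 0 °C to rt, in the dark
Reagents that add atoms: none
Why: DDQ forms a charge-transfer complex with ring C, the electron-rich arene, and removes hydride from C2, giving a benzylic cation delocalised onto the para methoxy oxygen, the O-methyl counterpart of a quinone methide. The C5 hydroxyl captures this cation and forms O1–C2; ring B closes in the 5-exo-trig mode, since the cationic carbon's bond to the arene lies outside the new ring. The closest known reaction type is the DDQ-mediated oxidative cyclisation (benzylic C–H etherification) of dibenzylbutane-1,4-diols to aryltetrahydrofuran lignans. Site selectivity is secured by the substrate: C2 is the only benzylic sp3 carbon, ring A is deactivated by the C7 carbonyl, and both phenols are silylated. Between the two hydroxyls, only the C5 hydroxyl can form a five-membered ring; the C6 hydroxyl would give an oxetane. The new stereocentre C2 is controlled by C3: in the envelope transition state the aryl group takes the face opposite the C3 hydroxymethyl group, giving 2,3-trans (2S), and the weakly acidic reduced quinone allows the benzylic ether to re-ionise towards the same isomer. The step also needs selectivity against a second hydride abstraction from the new benzylic ether, which the substrate does not provide and which is sought through the near-stoichiometric charge of oxidant and the exclusion of water. C3 and C4 are untouched, so 13 keeps the 3,4-cis relationship inherited from the trans lactone.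

Step 10
Reactants: 13 silylated 3,4-cis ring B ketone, [(2S,3R,4R)-2-[3-(tert-butyldimethylsilyloxy)-4-methoxyphenyl]-3-(hydroxymethyl)oxolan-4-yl][3-(tert-butyldimethylsilyloxy)-4-methoxyphenyl]methanone
Product: 15 [(2S,3R,4S)-2-(3-hydroxy-4-methoxyphenyl)-3-(hydroxymethyl)oxolan-4-yl](3-hydroxy-4-methoxyphenyl)methanone (target; ring B numbering as above), via 3,4-cis bisphenol 14 (not isolated)
Conditions: TBAF (2.2 equiv), THF, 0 °C; then K2CO3 (0.3 equiv), MeOH, rt; aq. NH4Cl
Reagents that add atoms: none
Why: Fluoride-induced desilylation of the two aryl silyl ethers, then base-mediated epimerisation through the C4 enolate, which should settle the aroyl group trans to the C3 hydroxymethyl group (all-trans, 4S). Ring opening by β-elimination of O1 would be the reverse of a 5-endo-trig closure and has poor orbital overlap, so enolate reprotonation should be the faster process. C2 and C3 are not affected.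

## Compound list

1 | isovanillin (3-hydroxy-4-methoxybenzaldehyde) | COc1ccc(C=O)cc1O | starting material
2 | dimethyl succinate | COC(=O)CCC(=O)OC | starting material
3 | (E)-4-(3-hydroxy-4-methoxyphenyl)-3-(methoxycarbonyl)but-3-enoic acid | COC(=O)/C(CC(=O)O)=C/c1ccc(OC)c(O)c1 | intermediate
4 | (3R)-3-[(3-hydroxy-4-methoxyphenyl)methyl]-4-methoxy-4-oxobutanoic acid | COC(=O)[C@H](Cc1ccc(OC)c(O)c1)CC(=O)O | intermediate
5 | (3R)-4-hydroxy-3-[(3-hydroxy-4-methoxyphenyl)methyl]butanoic acid | OC(=O)C[C@@H](Cc1ccc(OC)c(O)c1)CO | intermediate (not isolated)
6 | (4R)-4-[(3-hydroxy-4-methoxyphenyl)methyl]oxolan-2-one | O=C1C[C@@H](Cc2ccc(OC)c(O)c2)CO1 | intermediate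
7 | (4R)-4-{[3-(tert-butyldimethylsilyloxy)-4-methoxyphenyl]methyl}oxolan-2-one | O=C1C[C@@H](Cc2ccc(OC)c(O[Si](C)(C)C(C)(C)C)c2)CO1 | intermediate
8 | 3-(tert-butyldimethylsilyloxy)-4-methoxybenzaldehyde | COc1ccc(C=O)cc1O[Si](C)(C)C(C)(C)C | intermediate
9 | lithium enolate of 7 | [Li]OC1=C[C@@H](Cc2ccc(OC)c(O[Si](C)(C)C(C)(C)C)c2)CO1 | intermediate (not isolated)
10 | (3S,4R)-3-{hydroxy[3-(tert-butyldimethylsilyloxy)-4-methoxyphenyl]methyl}-4-{[3-(tert-butyldimethylsilyloxy)-4-methoxyphenyl]methyl}oxolan-2-one, both carbinol epimers | COc1ccc(C(O)[C@H]2C(=O)OC[C@@H]2Cc2ccc(OC)c(O[Si](C)(C)C(C)(C)C)c2)cc1O[Si](C)(C)C(C)(C)C | intermediate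
11 | (2R,3R)-2-{hydroxy[3-(tert-butyldimethylsilyloxy)-4-methoxyphenyl]methyl}-3-{[3-(tert-butyldimethylsilyloxy)-4-methoxyphenyl]methyl}butane-1,4-diol, both carbinol epimers | COc1ccc(C(O)[C@@H](CO)[C@@H](Cc2ccc(OC)c(O[Si](C)(C)C(C)(C)C)c2)CO)cc1O[Si](C)(C)C(C)(C)C | intermediate
12 | (2R,3R)-2-[3-(tert-butyldimethylsilyloxy)-4-methoxybenzoyl]-3-{[3-(tert-butyldimethylsilyloxy)-4-methoxyphenyl]methyl}butane-1,4-diol | COc1ccc(C(=O)[C@@H](CO)[C@@H](Cc2ccc(OC)c(O[Si](C)(C)C(C)(C)C)c2)CO)cc1O[Si](C)(C)C(C)(C)C | intermediate
13 | [(2S,3R,4R)-2-[3-(tert-butyldimethylsilyloxy)-4-methoxyphenyl]-3-(hydroxymethyl)oxolan-4-yl][3-(tert-butyldimethylsilyloxy)-4-methoxyphenyl]methanone | COc1ccc(C(=O)[C@H]2CO[C@H](c3ccc(OC)c(O[Si](C)(C)C(C)(C)C)c3)[C@H]2CO)cc1O[Si](C)(C)C(C)(C)C | intermediate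
14 | [(2S,3R,4R)-2-(3-hydroxy-4-methoxyphenyl)-3-(hydroxymethyl)oxolan-4-yl](3-hydroxy-4-methoxyphenyl)methanone | COc1ccc(C(=O)[C@H]2CO[C@H](c3ccc(OC)c(O)c3)[C@H]2CO)cc1O | intermediate (not isolated)
15 | [(2S,3R,4S)-2-(3-hydroxy-4-methoxyphenyl)-3-(hydroxymethyl)oxolan-4-yl](3-hydroxy-4-methoxyphenyl)methanone | COc1ccc(C(=O)[C@@H]2CO[C@H](c3ccc(OC)c(O)c3)[C@H]2CO)cc1O | target

## Step count and least certain steps

Total: 10 steps. Longest linear sequence: 9 steps (steps 1–4 and 6–10); step 5 is a one-step branch to 8.

**Step 9 (key step).** The most likely failure is over-oxidation. The new benzylic ether C2–H of 13 is at least as easily abstracted as the C2–H of 12, which would open ring B again after work-up. Lesser risks are proton loss from C3 to a styrene, capture of the cation by the C7 carbonyl oxygen, and slow hydride abstraction because a silyloxy group donates less than an alkoxy group.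

The fallback generates the same C2 cation by ionising a benzylic alcohol, with no oxidant present; it sets out from 8 and comes back to the route at 13. Aldehyde 8 is converted with propane-1,3-dithiol and BF3·OEt2 into 2-[3-(tert-butyldimethylsilyloxy)-4-methoxyphenyl]-1,3-dithiane F1. F1 is deprotonated with n-BuLi at −78 °C and added in conjugate fashion to (5R)-5-[(1R,2S,5R)-menthyloxy]furan-2(5H)-one (SMILES O=C1C=C[C@H](O[C@@H]2C[C@H](C)CC[C@H]2C(C)C)O1), trans to the menthyloxy group. The resulting lactone enolate is trapped with a second equivalent of 8, trans to the new substituent, giving the three-component lactone F2. LiAlH4 reduces the lactone carbonyl and the masked aldehyde of F2, with loss of menthol, to the dithiane triol F3, in which C2 is a benzylic alcohol and C7 is masked. Camphorsulfonic acid in CH2Cl2 ionises C2 of F3 and the C5 hydroxyl closes ring B, trans to the C3 hydroxymethyl group, giving the ring B dithiane F4, which is 13 with C7 as its 1,3-dithiane. MeI and CaCO3 in aqueous MeCN unmask the ketone of F4 and give 13.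

**Step 10.** The risks are base-induced cleavage of the C5–O1 bond from the C4 enolate, incomplete equilibration at C4, and holding back of the cis isomer as a cyclic hemiketal between the C6 hydroxyl and C7.

The fallback separates the two events and avoids phenoxide and protic base; it sets out from 13 and comes back to the route at 15. C4 is equilibrated while the phenols are still silylated, with catalytic DBU in dry toluene, to the all-trans bis-silyl ether F5. The silyl groups of F5 are then removed with the acidic fluoride source HF·pyridine in THF at 0 °C, giving 15.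

**Step 1.** The risks are low conversion because the phenoxide of 1 lowers the electrophilicity of the aldehyde, and ester cleavage by adventitious hydroxide during the long heating.

The fallback runs the condensation on a benzyl-protected aldehyde; it sets out from 1 and 2 and comes back to the route at 6. Compound 1 is benzylated with benzyl bromide and K2CO3 in DMF to 3-(benzyloxy)-4-methoxybenzaldehyde F6. F6 is condensed with 2 under the conditions of step 1 to the benzyl-protected half-ester F7. F7 is hydrogenated as in step 2 to the benzyl-protected (R)-acid F8; the catalyst [Rh(cod)((S,S)-Et-DuPhos)]BF4 does not cleave benzyl ethers. F8 is reduced as in step 3 through the benzyl-protected hydroxy acid F9, formed in the flask, to the benzyl-protected lactone F10. H2 and Pd/C in EtOAc remove the benzyl group from F10 and give 6.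

**Step 2.** The risk is erosion of enantioselectivity, for instance through the free phenol or a geometric mixture of 3. This would carry through the whole route because C3 is the only centre set by a reagent.

The fallback uses classical resolution instead of asymmetric catalysis; it sets out from 3 and comes back to the route at 4. Compound 3 is hydrogenated with H2 and Pd/C in MeOH to the racemic half-ester F11. F11 is resolved by crystallisation of its salt with one hand of 1-phenylethylamine, to be chosen by screening, giving the diastereomerically pure ammonium salt F12. Acidification of F12 releases 4; the unwanted enantiomer could be recycled separately.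

## Further compounds

F1 | step 9 | 2-[3-(tert-butyldimethylsilyloxy)-4-methoxyphenyl]-1,3-dithiane | COc1ccc(C2SCCCS2)cc1O[Si](C)(C)C(C)(C)C
F2 | step 9 | (3S,4R,5R)-configured three-component lactone: 5-(menthyloxy)oxolan-2-one with the 2-aryl-1,3-dithian-2-yl group at C4 and the aryl(hydroxy)methyl group at C3, all ring substituents mutually trans, both carbinol epimers | O=C1[C@H](C(O)c2ccc(OC)c(O[Si](C)(C)C(C)(C)C)c2)[C@@H](C2(c3ccc(OC)c(O[Si](C)(C)C(C)(C)C)c3)SCCCS2)[C@H](O[C@@H]2C[C@H](C)CC[C@H]2C(C)C)O1
F3 | step 9 | dithiane triol: 2-{2-[3-(tert-butyldimethylsilyloxy)-4-methoxyphenyl]-1,3-dithian-2-yl}-3-{hydroxy[3-(tert-butyldimethylsilyloxy)-4-methoxyphenyl]methyl}butane-1,4-diol, backbone configured as in 12, both carbinol epimers | COc1ccc(C2(SCCCS2)[C@@H](CO)[C@H](CO)C(O)c2ccc(OC)c(O[Si](C)(C)C(C)(C)C)c2)cc1O[Si](C)(C)C(C)(C)C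
F4 | step 9 | ring B dithiane: 13 with C7 as its 1,3-dithiane | COc1ccc(C2(SCCCS2)[C@H]2CO[C@H](c3ccc(OC)c(O[Si](C)(C)C(C)(C)C)c3)[C@H]2CO)cc1O[Si](C)(C)C(C)(C)C
F5 | step 10 | [(2S,3R,4S)-2-[3-(tert-butyldimethylsilyloxy)-4-methoxyphenyl]-3-(hydroxymethyl)oxolan-4-yl][3-(tert-butyldimethylsilyloxy)-4-methoxyphenyl]methanone (all-trans bis-silyl ether of 15) | COc1ccc(C(=O)[C@@H]2CO[C@H](c3ccc(OC)c(O[Si](C)(C)C(C)(C)C)c3)[C@H]2CO)cc1O[Si](C)(C)C(C)(C)C
F6 | step 1 | 3-(benzyloxy)-4-methoxybenzaldehyde | COc1ccc(C=O)cc1OCc1ccccc1
F7 | step 1 | (E)-4-[3-(benzyloxy)-4-methoxyphenyl]-3-(methoxycarbonyl)but-3-enoic acid | COC(=O)/C(CC(=O)O)=C/c1ccc(OC)c(OCc2ccccc2)c1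
F8 | step 1 | (3R)-3-{[3-(benzyloxy)-4-methoxyphenyl]methyl}-4-methoxy-4-oxobutanoic acid | COC(=O)[C@H](Cc1ccc(OC)c(OCc2ccccc2)c1)CC(=O)O
F9 | step 1 | (3R)-3-{[3-(benzyloxy)-4-methoxyphenyl]methyl}-4-hydroxybutanoic acid | OC(=O)C[C@@H](Cc1ccc(OC)c(OCc2ccccc2)c1)CO
F10 | step 1 | (4R)-4-{[3-(benzyloxy)-4-methoxyphenyl]methyl}oxolan-2-one | O=C1C[C@@H](Cc2ccc(OC)c(OCc3ccccc3)c2)CO1
F11 | step 2 | racemic 3-[(3-hydroxy-4-methoxyphenyl)methyl]-4-methoxy-4-oxobutanoic acid | COC(=O)C(Cc1ccc(OC)c(O)c1)CC(=O)O
F12 | step 2 | 1-phenylethylammonium salt of 4 (one hand of the amine, whose configuration the SMILES omits) | COC(=O)[C@H](Cc1ccc(OC)c(O)c1)CC(=O)O.CC(N)c1ccccc1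
A1 | alternative 1 | 3-methoxyfuran | COc1ccoc1
A2 | alternative 1 | terminal ynone: ring B with C2 3-(benzyloxy)-4-methoxyphenyl, C3 (benzyloxy)methyl and C4 prop-2-ynoyl, configured as in 15 | C#CC(=O)[C@@H]1CO[C@H](c2ccc(OC)c(OCc3ccccc3)c2)[C@H]1COCc1ccccc1
A3 | alternative 1 | 15 with the ring C phenol and the C6 alcohol as benzyl ethers | COc1ccc(C(=O)[C@@H]2CO[C@H](c3ccc(OC)c(OCc4ccccc4)c3)[C@H]2COCc2ccccc2)cc1O
A4 | alternative 2 | 1-[3-(benzyloxy)-4-methoxyphenyl]-3-{[(1S)-1-[3-(benzyloxy)-4-methoxyphenyl]prop-2-en-1-yl]oxy}propan-1-one | COc1ccc(C(=O)CCO[C@@H](C=C)c2ccc(OC)c(OCc3ccccc3)c2)cc1OCc1ccccc1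
A5 | alternative 2 | ferrocenium hexafluorophosphate, [Fe(C5H5)2]PF6 | [Fe+3].c1cc[cH-]c1.c1cc[cH-]c1.F[P-](F)(F)(F)(F)F
A6 | alternative 2 | TEMPO, (2,2,6,6-tetramethylpiperidin-1-yl)oxyl | CC1(C)CCCC(C)(C)N1[O]
A7 | alternative 2 | dibenzyl ether of 15 with the C6 oxygen as its 2,2,6,6-tetramethylpiperidin-1-yl ether | COc1ccc(C(=O)[C@@H]2CO[C@H](c3ccc(OC)c(OCc4ccccc4)c3)[C@H]2CON2C(C)(C)CCCC2(C)C)cc1OCc1ccccc1
A8 | alternative 3 | ring B core: C2 acetoxy lactol with C3 acetoxymethyl and C4 chlorocarbonyl, C3 and C4 configured as in 15 | CC(=O)OC[C@@H]1C(OC(C)=O)OC[C@H]1C(=O)Cl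
A9 | alternative 3 | 2-methoxyphenyl acetate | COc1ccccc1OC(C)=O
A10 | alternative 3 | trifluoromethanesulfonic acid | OS(=O)(=O)C(F)(F)F
A11 | alternative 3 | triacetate of 15 | COc1ccc(C(=O)[C@@H]2CO[C@H](c3ccc(OC)c(OC(C)=O)c3)[C@H]2COC(C)=O)cc1OC(C)=O
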